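## Analysis of the target

The target 15 is a depside: two fully substituted benzene rings joined by one aryl ester, with no stereocentre. Ring A is a methyl salicylate (C1 CO2Me, C2 OH) with methyl groups on C3, C5 and C6 and the depside oxygen on C4. Ring B is the acyl partner, a 5'-chloro-2'-hydroxy-4'-methoxy-3',6'-dimethylbenzoyl group. The sensitive groups are the central aryl ester (nucleophiles, base), the two chelated phenols (oxidants), the aryl chloride (reductive conditions) and the methyl ester. The difficulty is twofold: twelve substituents must each be placed without ambiguity, and the linking ester joins an oxygen flanked by the C3 and C5 methyl groups to a carbonyl flanked by the C2' hydroxyl and the C6' methyl group, so ordinary acyl substitution is slow. Two pairs of similar oxygens (O2/O4 on ring A, O2'/O4' on ring B) also have to be told apart. The strategy rests on ring A: C4 is meta to the C2 hydroxyl and lies between the methyl-bearing C3 and C5, so in the parent salicylate 4 it is the only ring carbon that carries hydrogen, and its neighbour C5 is para to the phenol. C5 can therefore be oxidised to a quaternary, acyloxy-bearing carbon, and the acyloxy group can then be handed on to C4.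

## Retrosynthetic reasoning

15 ⇒ 14 (O–acetyl bond on O2'). The last disconnection is a protecting group. The ring B phenol has to be masked while a phenol oxidant is in the flask. An acetate is chosen because a small aryl acetate is removed by transesterification under conditions that the doubly ortho-flanked depside carbonyl of 14 does not answer to.

14 ⇒ 12 (C4–O bond of ring A). The aryl–oxygen bond is cut, not the acyl–oxygen bond. Cutting the acyl–oxygen bond would require a bimolecular attack of a 3,5-dimethyl-flanked phenol on a 2',6'-disubstituted carbonyl. Cutting C4–O lets the ester oxygen arrive intramolecularly: the aroyloxy group is moved back to C5 and C4 receives hydrogen, which gives the cross-conjugated dienone 12. The forward reaction is the acid-promoted 1,2-acyloxy shift of a para-quinol ester through the bridged ion 13, ending with loss of the C4 proton. It must prefer acyloxy over methyl migration and must end on C4. Because C4 is the only hydrogen-bearing ring carbon of 12, the regiochemistry is fixed by the substrate, and the rest of ring A arrives complete.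

12 ⇒ 4 + 11 (C5–O bond). The quaternary C5–O bond is traced to an oxidative dearomatisation of the phenol 4, in which C5, para to the phenol oxygen, becomes electrophilic. The ring B carboxylate is delivered as a ligand of the aryl-λ3-iodane 11, so that it is the only nucleophile present. The new C5 stereocentre is formed as a racemate, which is acceptable because the key step removes it.

11 ⇒ 9 + 10 (two I–O bonds). The carboxylate ligands of 10 are exchanged for two molecules of the acid 9. The exchange takes place at the carboxyl oxygen, away from the shielded carbonyl carbon, and is driven by removal of the volatile acid that is displaced.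

9 ⇒ 8 ⇒ 7 ⇒ 6 ⇒ 5 (O-acetyl, ester C–O, C5'–Cl and O4'–CH3 bonds). Ring B needs no skeletal bond formation: 5 already has the carbon framework and both oxygens. The order is set by selectivity. The non-chelated O4' is methylated first. Chlorination then has a single free ring position. The ester is cleaved after chlorination, because a free electron-rich acid would invite ipso attack. The acetate is put on last, because the ester cleavage would remove it.

4 ⇒ 3 ⇒ 2 ⇒ 1 (C1–carboxyl bond). The carboxyl carbon is introduced at the one free ortho position of the phenol 1 as a formyl group, which is then oxidised and esterified. The other unsubstituted carbon of 1 is meta to the hydroxyl and is left alone; it becomes C4, the hydrogen-bearing terminus that the key step needs.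

## Alternatives that were turned down

Alternative 1: Ring A is dismantled completely by cutting C2–C3, C4–C5 and C1–C2, which leads to the diazo ketone A2 (methyl (2E)-5-diazo-3-methyl-4-oxohex-2-enoate) and the silyl ynol ether A3 (1-(triisopropylsilyloxy)propyne). In the forward direction, irradiation of A2 triggers a Wolff rearrangement. (2+2) cycloaddition with A3, four-electron ring opening and six-electron ring closure then give A1 (methyl 2-hydroxy-3,5,6-trimethyl-4-(triisopropylsilyloxy)benzoate).
- For: every substituent of ring A is placed by the mechanism, the two oxygens are differentiated from the outset (O2 free, O4 silylated), and the approach is convergent. On regiochemical certainty it is stronger than the chosen route, which depends on the selectivity of a migration.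
- Against: A1 is only ring A. The depside bond must still be made by desilylation and acylation of the C3/C5-flanked oxygen with the hindered acid 9, followed by deacetylation, so three steps follow the key step instead of one. A2 requires a diazo transfer and photochemical equipment.
- Comparison: this route builds from acyclic pieces a ring whose three methyl groups the commodity phenol 1 already supplies. The chosen strategy needs only one C–H to C–O conversion on ring A and makes that bond with the acyl group already attached.

Alternative 2: Ring B is the ring that is built, by cutting C1'–C2' and C5'–C6'. This leads to the ring A aryl but-2-ynoate A5 (methyl 4-(but-2-ynoyloxy)-2-(methoxymethoxy)-3,5,6-trimethylbenzoate) and the diene A6 (1,3-dimethoxy-2-methyl-1-(trimethylsilyloxy)buta-1,3-diene). In the forward (4+2) cycloaddition the CH2 terminus of A6 bonds to the methyl-bearing alkyne carbon (C6') and the ketene acetal carbon bonds to C1'. Loss of the C2' methoxy group and of the silyl group on mild acid work-up aromatises the adduct to A4 (methyl 4-[(2-hydroxy-4-methoxy-3,6-dimethylbenzoyl)oxy]-2-(methoxymethoxy)-3,5,6-trimethylbenzoate).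
- For: the ester to the ring A oxygen is made while the acyl group is still a slim butynoyl unit, and the hindrance is built up afterwards. The polarised diene fixes the ring B substitution pattern. On the ester linkage this is as strong as or stronger than the chosen route, because no bulky partner has to meet a flanked oxygen.
- Against: A5 presupposes a ring A that already carries the C4 oxygen, so the problem that the chosen key step solves is left open. An internal alkyne with a β-methyl group and a 2-methyl diene make a sluggish pair, and the diene is thermally fragile. A4 lacks the C5' chlorine and carries an acetal on O2, so chlorination and acetal cleavage must follow.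
- Comparison: two steps after the key step against one, and a longer preparation of the ring A partner. The chosen route provides the ring A oxygenation and the depside connection in the same operation.

Alternative 3: Ring A is folded from a chain by cutting C1–C6. The precursor is the triketo ester A9 (methyl 4,6-dimethyl-3,5,7-trioxooctanoate), which is released from the dioxinone A8 (2,2-dimethyl-6-(4-methyl-3,5-dioxohexan-2-yl)-4H-1,3-dioxin-4-one). In the forward direction, heating A8 in the alcohol that supplies the ester methyl group opens the dioxinone ring by a retro-(4+2) process, and the solvent captures the product as A9. Mild base then lets the C2 methylene of A9 add to the C7 ketone, and dehydration and enolisation give A7 (methyl 2,4-dihydroxy-3,5,6-trimethylbenzoate).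
- For: it is short and biomimetic, and it gives both ring A oxygens in the correct pattern without protecting groups. If the folding works, it may reach ring A in as few steps as the chosen route or fewer, and each bond formation is of a well-known type.
- Against: A8 and A9 carry two epimerisable methyl-bearing carbons between carbonyl groups and are open to retro-Claisen cleavage and to other cyclisation modes (lactonisation, alternative aldol closures). A8 itself needs several C-acylation steps. A7 must still be acylated at O4 with the hindered acid 9 and then deacetylated.
- Comparison: the chosen route starts from an aromatic ring in which all C–C bonds are already present. It forms the C4–O bond with the carboxylate acting as an oxygen nucleophile, so the hindered ester is never made by acyl substitution. The price is reliance on a migration that has not been tested with so bulky an acyl group.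

Key step: step 10

Remark on the chemistry: ring A keeps the locants of the target (C1 carries CO2Me) in all intermediates, including the dearomatised ones, and ring B carries primed locants. Compounds 12 and 13 are racemic; the target has no stereocentre, so no enantiocontrol is attempted. Compounds 1, 5 and 10 are taken as purchasable.

## Route

Step 1
Reactants: 1 2,4,5-trimethylphenol
Product: 2 2-hydroxy-3,5,6-trimethylbenzaldehyde
Conditions: MgCl2, Et3N, (CH2O)n, MeCN, reflux; then 1 M HCl
Reagents that add atoms: formaldehyde (as paraformaldehyde), C=O
Why: Casnati–Skattebøl ortho-formylation: the magnesium phenoxide directs hydroxymethylation to the only free ortho carbon, and a second equivalent of formaldehyde oxidises the benzylic alkoxide by hydride transfer. The free carbon meta to the hydroxyl (the later C4) is not attacked.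

Step 2
Reactants: 2 2-hydroxy-3,5,6-trimethylbenzaldehyde
Product: 3 2-hydroxy-3,5,6-trimethylbenzoic acid
Conditions: NaClO2, NaH2PO4, 2-methylbut-2-ene, t-BuOH/H2O, 0 °C to rt
Reagents that add atoms: sodium chlorite, [Na+].[O-]Cl=O
Why: Pinnick oxidation: chlorous acid adds to the aldehyde and fragments to the acid; the alkene traps the hypochlorous acid released, so the electron-rich ring with its free C4–H is not chlorinated.

Step 3
Reactants: 3 2-hydroxy-3,5,6-trimethylbenzoic acid
Product: 4 methyl 2-hydroxy-3,5,6-trimethylbenzoate
Conditions: MeI, KHCO3, DMF, rt
Reagents that add atoms: iodomethane, CI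
Why: SN2 O-alkylation of the carboxylate, which avoids addition to the doubly ortho-substituted carbonyl carbon; KHCO3 is too weak a base to ionise the chelated phenol, so the phenol is not methylated.

Step 4
Reactants: 5 methyl 2,4-dihydroxy-3,6-dimethylbenzoate
Product: 6 methyl 2-hydroxy-4-methoxy-3,6-dimethylbenzoate
Conditions: MeI (1.1 equiv), K2CO3, acetone, reflux
Reagents that add atoms: iodomethane, CI
Why: Williamson ether synthesis: the C2 hydroxyl is tied up in a hydrogen bond to the ester carbonyl and is far less acidic and nucleophilic, so the C4 hydroxyl should be methylated selectively.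

Step 5
Reactants: 6 methyl 2-hydroxy-4-methoxy-3,6-dimethylbenzoate
Product: 7 methyl 5-chloro-2-hydroxy-4-methoxy-3,6-dimethylbenzoate
Conditions: SO2Cl2 (1.05 equiv), CH2Cl2, 0 °C to rt
Reagents that add atoms: sulfuryl chloride, O=S(=O)(Cl)Cl
Why: Electrophilic aromatic chlorination at C5, the only unsubstituted ring carbon, which is para to the C2 hydroxyl and ortho to the methoxy group; ionic conditions in the dark leave the benzylic methyl groups alone.

Step 6
Reactants: 7 methyl 5-chloro-2-hydroxy-4-methoxy-3,6-dimethylbenzoate
Product: 8 5-chloro-2-hydroxy-4-methoxy-3,6-dimethylbenzoic acid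
Conditions: KOH, DMSO/H2O, 80 °C; then cold 1 M HCl
Reagents that add atoms: potassium hydroxide, [K+].[OH-]
Why: Saponification of a di-ortho-substituted benzoate needs poorly solvated hydroxide in aqueous DMSO; acidification in the cold should prevent protodecarboxylation of the electron-rich salicylic acid. The aryl chloride and the aryl methyl ether are inert.

Step 7
Reactants: 8 5-chloro-2-hydroxy-4-methoxy-3,6-dimethylbenzoic acid
Product: 9 2-acetoxy-5-chloro-4-methoxy-3,6-dimethylbenzoic acid
Conditions: Ac2O, pyridine, DMAP (cat.), CH2Cl2, 0 °C to rt; then H2O
Reagents that add atoms: acetic anhydride, CC(=O)OC(C)=O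
Why: Nucleophile-catalysed O-acetylation of the phenol, as in the acetylation of salicylic acid; the aqueous stir returns the carboxyl group to the free acid if it was acylated. The acetate shields the ring B phenol from the oxidant of steps 8 and 9.

Step 8
Reactants: 9 2-acetoxy-5-chloro-4-methoxy-3,6-dimethylbenzoic acid (2.05 equiv); 10 (diacetoxyiodo)benzene
Product: 11 bis[(2-acetoxy-5-chloro-4-methoxy-3,6-dimethylbenzoyl)oxy](phenyl)-λ3-iodane
Conditions: PhCl, 50 °C, reduced pressure (AcOH distilled off, repeated)
Reagents that add atoms: none
Why: Carboxylate ligand exchange at trivalent iodine is an equilibrium that is pulled over by removing the volatile acetic acid. The exchange occurs at the carboxyl oxygen, so the hindrance around the carbonyl carbon of 9 does not matter.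

Step 9
Reactants: 4 methyl 2-hydroxy-3,5,6-trimethylbenzoate; 11 bis[(2-acetoxy-5-chloro-4-methoxy-3,6-dimethylbenzoyl)oxy](phenyl)-λ3-iodane (1.1 equiv)
Product: 12 racemic methyl 5-[(2-acetoxy-5-chloro-4-methoxy-3,6-dimethylbenzoyl)oxy]-3,5,6-trimethyl-2-oxocyclohexa-3,6-diene-1-carboxylate
Conditions: (CF3)2CHOH/CH2Cl2, 0 °C to rt
Reagents that add atoms: none
Why: Oxidative dearomatisation of a para-alkylphenol by a [bis(acyloxy)iodo]arene (Wessely-type acyloxylation): the phenol displaces one carboxylate on iodine, and a ring B carboxylate adds to C5, para to the oxygen, as iodobenzene leaves. The C5 stereocentre forms without control, so 12 is racemic, which does not matter because step 10 erases it. Attack at C3 instead would give a regioisomer that reaches the same arenium ion in step 10, since C3 also adjoins C4, so the crude product can be carried on.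

Step 10
Reactants: 12 racemic methyl 5-[(2-acetoxy-5-chloro-4-methoxy-3,6-dimethylbenzoyl)oxy]-3,5,6-trimethyl-2-oxocyclohexa-3,6-diene-1-carboxylate
Product: 14 methyl 4-[(2-acetoxy-5-chloro-4-methoxy-3,6-dimethylbenzoyl)oxy]-2-hydroxy-3,5,6-trimethylbenzoate, via bridged 1,3-dioxolan-2-ylium trifluoroacetate 13 (not isolated)
Conditions: CF3CO2H/CH2Cl2 (1:4), 0 °C to rt
Reagents that add atoms: none
Why: Protonation of the C2 carbonyl of 12 spreads positive charge to C4 and C6, the two neighbours of quaternary C5, and the carbonyl oxygen of the C5 ester adds to C4 in a 5-exo-trig closure to give the cis-fused 1,3-dioxolan-2-ylium ion 13, the same neighbouring-group bridge that 2,6-disubstituted benzoates form in other cationic settings. Heterolysis of the C5–O bond of 13 leaves the aroyloxy group on C4 and a tertiary cation on C5 that is the arenium ion of 14; loss of the C4 proton restores the aromatic ring and makes the shift irreversible. The closest known reaction type is the acid-promoted rearrangement of para-quinol acetates to resorcinol monoacetates, a dienone–phenol rearrangement in which acyloxy moves instead of alkyl. No ring of 14 is closed (the five-membered ring of 13 is transient and cis-fused by necessity) and no stereocentre is made; the racemic C5 centre of 12 is erased. The step needs acyloxy to move in preference to the C5 methyl group, which lone-pair bridging secures because a methyl shift has no comparably low-energy path. It also needs C4 as the terminus: bridging toward C6 is possible and is even favoured electronically (C6 is β to both the ketone and the C1 ester), but the resulting ion has a quaternary C6 with no proton to lose and no neutral dienone form, so it can only return, and material leaves solely by way of C4. A Brønsted acid is chosen over a chelating Lewis acid so that the C1 ester and C2 ketone are not locked into a chelate that would steer charge to C6; the aryl acetate, aryl chloride, ether and esters are inert to these conditions.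

Step 11
Reactants: 14 methyl 4-[(2-acetoxy-5-chloro-4-methoxy-3,6-dimethylbenzoyl)oxy]-2-hydroxy-3,5,6-trimethylbenzoate
Product: 15 methyl 4-[(5-chloro-2-hydroxy-4-methoxy-3,6-dimethylbenzoyl)oxy]-2-hydroxy-3,5,6-trimethylbenzoate
Conditions: K2CO3 (2 equiv), MeOH, 0 °C; then cold 1 M HCl
Reagents that add atoms: none
Why: Transesterification of an aryl acetate by methoxide is fast at the small acetyl carbonyl. The depside carbonyl is flanked by C2'–O and the C6' methyl group on one side and by a 3,5-dimethylaryloxy group on the other, and should not be attacked at 0 °C. Exchange at the ring A methyl ester is degenerate in MeOH.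

## Compound list

1 | 2,4,5-trimethylphenol | Cc1cc(C)c(C)cc1O | starting material
2 | 2-hydroxy-3,5,6-trimethylbenzaldehyde | O=Cc1c(C)c(C)cc(C)c1O | intermediate
3 | 2-hydroxy-3,5,6-trimethylbenzoic acid | OC(=O)c1c(C)c(C)cc(C)c1O | intermediate
4 | methyl 2-hydroxy-3,5,6-trimethylbenzoate | COC(=O)c1c(C)c(C)cc(C)c1O | intermediate
5 | methyl 2,4-dihydroxy-3,6-dimethylbenzoate | COC(=O)c1c(C)cc(O)c(C)c1O | starting material
6 | methyl 2-hydroxy-4-methoxy-3,6-dimethylbenzoate | COC(=O)c1c(C)cc(OC)c(C)c1O | intermediate
7 | methyl 5-chloro-2-hydroxy-4-methoxy-3,6-dimethylbenzoate | COC(=O)c1c(C)c(Cl)c(OC)c(C)c1O | intermediate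
8 | 5-chloro-2-hydroxy-4-methoxy-3,6-dimethylbenzoic acid | OC(=O)c1c(C)c(Cl)c(OC)c(C)c1O | intermediate
9 | 2-acetoxy-5-chloro-4-methoxy-3,6-dimethylbenzoic acid | OC(=O)c1c(C)c(Cl)c(OC)c(C)c1OC(C)=O | intermediate
10 | (diacetoxyiodo)benzene | CC(=O)OI(OC(C)=O)c1ccccc1 | starting material
11 | bis[(2-acetoxy-5-chloro-4-methoxy-3,6-dimethylbenzoyl)oxy](phenyl)-λ3-iodane | CC(=O)Oc1c(C)c(OC)c(Cl)c(C)c1C(=O)OI(OC(=O)c1c(C)c(Cl)c(OC)c(C)c1OC(C)=O)c1ccccc1 | intermediate
12 | racemic methyl 5-[(2-acetoxy-5-chloro-4-methoxy-3,6-dimethylbenzoyl)oxy]-3,5,6-trimethyl-2-oxocyclohexa-3,6-diene-1-carboxylate (para-quinol ester; C5 quaternary, C1=C6 and C3=C4 double bonds, C2 ketone) | COC(=O)C1=C(C)C(C)(OC(=O)c2c(C)c(Cl)c(OC)c(C)c2OC(C)=O)C=C(C)C1=O | intermediate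
13 | racemic cis-fused 2-(2-acetoxy-5-chloro-4-methoxy-3,6-dimethylphenyl)-6-hydroxy-5-(methoxycarbonyl)-3a,4,7-trimethyl-3a,7a-dihydro-1,3-benzodioxol-2-ylium trifluoroacetate (dioxolanylium bridge across C4 and C5 of ring A) | COC(=O)C1=C(C)C2(C)[O+]=C(c3c(C)c(Cl)c(OC)c(C)c3OC(C)=O)OC2C(C)=C1O.[O-]C(=O)C(F)(F)F | intermediate (not isolated)
14 | methyl 4-[(2-acetoxy-5-chloro-4-methoxy-3,6-dimethylbenzoyl)oxy]-2-hydroxy-3,5,6-trimethylbenzoate | COC(=O)c1c(C)c(C)c(OC(=O)c2c(C)c(Cl)c(OC)c(C)c2OC(C)=O)c(C)c1O | intermediate
15 | methyl 4-[(5-chloro-2-hydroxy-4-methoxy-3,6-dimethylbenzoyl)oxy]-2-hydroxy-3,5,6-trimethylbenzoate | COC(=O)c1c(C)c(C)c(OC(=O)c2c(C)c(Cl)c(OC)c(C)c2O)c(C)c1O | target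

## Step count and least certain steps

Total: 11 steps. Longest linear sequence: 8 steps (5 → 6 → 7 → 8 → 9 → 11 → 12 → 14 → 15, steps 4 to 11); the ring A branch (steps 1 to 3) joins at step 9.

**Step 10 (key step).** The most likely failure is that the bulky aryl group, twisted out of conjugation by its two ortho substituents, stabilises the bridged ion 13 less than a simple acetate would. A 1,2-shift of the C5 methyl group, or ionisation of the C5–O bond with loss of the carboxylic acid, could then compete with the acyloxy shift, particularly since charge is also drawn toward C6.

Fallback, setting out from 4 (with 9 and 10) and returning at 14: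
- 4 is oxidised with 10 in acetic acid to the para-quinol acetate, racemic methyl 5-acetoxy-3,5,6-trimethyl-2-oxocyclohexa-3,6-diene-1-carboxylate F1.
- The small acetoxy group of F1 is the classical migrating group, and CF3CO2H should convert F1 into methyl 4-acetoxy-2-hydroxy-3,5,6-trimethylbenzoate F2.
- K2CO3 in MeOH frees methyl 2,4-dihydroxy-3,5,6-trimethylbenzoate F3.
- Acid 9 is activated with trifluoroacetic anhydride in toluene as 2-acetoxy-5-chloro-4-methoxy-3,6-dimethylbenzoic trifluoroacetic anhydride F4. Its acylium ion acylates the non-chelated C4 hydroxyl of F3, the established way to join hindered depside halves, and this gives 14.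

**Step 9.** The most likely failures are slow exchange of the chelated, ester-deactivated phenol onto iodine, and loss of a proton from the C5 methyl group of the oxidised ring before the bulky, weakly nucleophilic carboxylate can add. The second process diverts material to benzylic products.

Fallback, setting out from 4 (with 9 and 10) and returning at 12:
- 4 is oxidised with 10 in aqueous MeCN, where water is the small nucleophile, to the para-quinol, racemic methyl 5-hydroxy-3,5,6-trimethyl-2-oxocyclohexa-3,6-diene-1-carboxylate F5.
- Acid 9 is converted with oxalyl chloride and catalytic DMF into 2-acetoxy-5-chloro-4-methoxy-3,6-dimethylbenzoyl chloride F6.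
- F5 is deprotonated with LiN(SiMe3)2 in THF at −78 °C to lithium 3-(methoxycarbonyl)-1,2,5-trimethyl-4-oxocyclohexa-2,5-dien-1-olate F7, which is acylated with F6 to give 12. Lithium alkoxides are the usual means of esterifying tertiary alcohols with 2,6-disubstituted aroyl chlorides.

**Step 8.** The most likely failure is incomplete ligand exchange, which would leave acetate on iodine; acetate would then be transferred to C5 in step 9 in competition with the ring B carboxylate.

Fallback, setting out from 9 and returning at 11: two equivalents of 9 are condensed with iodosylbenzene in CH2Cl2 over molecular sieves. Water is the only by-product and no acetate is ever present. This fallback makes no new compound (F0).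

**Step 6.** The most likely failures are very slow addition of hydroxide to the shielded carbonyl of the phenoxide form, and protodecarboxylation of the electron-rich salicylic acid during acidification if forcing conditions are needed.

Fallback, setting out from 7 and returning at 8: LiI in refluxing pyridine cleaves the ester by SN2 attack of iodide on the unhindered O–CH3 carbon rather than at the carbonyl. The aryl methyl ether, a far poorer leaving group, should survive, and cold acidification gives 8. This fallback makes no new compound (F0).

## Further compounds

F1 | step 10 | racemic methyl 5-acetoxy-3,5,6-trimethyl-2-oxocyclohexa-3,6-diene-1-carboxylate | COC(=O)C1=C(C)C(C)(OC(C)=O)C=C(C)C1=O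
F2 | step 10 | methyl 4-acetoxy-2-hydroxy-3,5,6-trimethylbenzoate | COC(=O)c1c(C)c(C)c(OC(C)=O)c(C)c1O
F3 | step 10 | methyl 2,4-dihydroxy-3,5,6-trimethylbenzoate | COC(=O)c1c(C)c(C)c(O)c(C)c1O
F4 | step 10 | 2-acetoxy-5-chloro-4-methoxy-3,6-dimethylbenzoic trifluoroacetic anhydride | CC(=O)Oc1c(C)c(OC)c(Cl)c(C)c1C(=O)OC(=O)C(F)(F)F
F5 | step 9 | racemic methyl 5-hydroxy-3,5,6-trimethyl-2-oxocyclohexa-3,6-diene-1-carboxylate | COC(=O)C1=C(C)C(C)(O)C=C(C)C1=O
F6 | step 9 | 2-acetoxy-5-chloro-4-methoxy-3,6-dimethylbenzoyl chloride | CC(=O)Oc1c(C)c(OC)c(Cl)c(C)c1C(Cl)=O
F7 | step 9 | racemic lithium 3-(methoxycarbonyl)-1,2,5-trimethyl-4-oxocyclohexa-2,5-dien-1-olate | [Li+].COC(=O)C1=C(C)C(C)([O-])C=C(C)C1=O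
F0 | step 8 | none | none
F0 | step 6 | none | none
A1 | alternative 1 | methyl 2-hydroxy-3,5,6-trimethyl-4-(triisopropylsilyloxy)benzoate | COC(=O)c1c(C)c(C)c(O[Si](C(C)C)(C(C)C)C(C)C)c(C)c1O
A2 | alternative 1 | methyl (2E)-5-diazo-3-methyl-4-oxohex-2-enoate | COC(=O)/C=C(C)/C(=O)C(C)=[N+]=[N-]
A3 | alternative 1 | 1-(triisopropylsilyloxy)propyne | CC#CO[Si](C(C)C)(C(C)C)C(C)C
A4 | alternative 2 | methyl 4-[(2-hydroxy-4-methoxy-3,6-dimethylbenzoyl)oxy]-2-(methoxymethoxy)-3,5,6-trimethylbenzoate | COC(=O)c1c(C)c(C)c(OC(=O)c2c(C)cc(OC)c(C)c2O)c(C)c1OCOC
A5 | alternative 2 | methyl 4-(but-2-ynoyloxy)-2-(methoxymethoxy)-3,5,6-trimethylbenzoate | COC(=O)c1c(C)c(C)c(OC(=O)C#CC)c(C)c1OCOC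
A6 | alternative 2 | 1,3-dimethoxy-2-methyl-1-(trimethylsilyloxy)buta-1,3-diene | COC(=C)C(C)=C(OC)O[Si](C)(C)C
A7 | alternative 3 | methyl 2,4-dihydroxy-3,5,6-trimethylbenzoate | COC(=O)c1c(C)c(C)c(O)c(C)c1O
A8 | alternative 3 | 2,2-dimethyl-6-(4-methyl-3,5-dioxohexan-2-yl)-4H-1,3-dioxin-4-one | CC(=O)C(C)C(=O)C(C)C1=CC(=O)OC(C)(C)O1
A9 | alternative 3 | methyl 4,6-dimethyl-3,5,7-trioxooctanoate | COC(=O)CC(=O)C(C)C(=O)C(C)C(C)=O
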